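**Retrosynthetic overview**

- The route rests on ring A: a 4-methoxysalicyl ketone with C1' acyl, C2' OH, C3' geranyl flanked by both oxygens, C4' OMe, and C5'/C6' H. A 2-substituted 1,1,3-trioxygenated butadiene and a terminal ynone assemble this pattern directly.
- Last disconnection: the silyl ether on the ring B phenol (C4–O).
- Key disconnection: C1'–C2' and C5'–C6' of ring A, by Diels–Alder benzannulation of vinylketene acetal 15 with the alkyne of enynone 7. Ring A is the only ring formed; ring B comes in with aldehyde 1.
- Diene 15 comes from methyl acetoacetate and geranyl bromide (C-alkylation, O-methylation, γ-enolization/O-silylation).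
- Enynone 7 comes from commercial 4-(tert-butyldimethylsilyloxy)benzaldehyde by Horner–Wadsworth–Emmons olefination to a Weinreb amide, then ethynyl Grignard addition.

Key step: step 6

Assumption: enol ether 13 may form as an E/Z mixture and is drawn as E. This double bond becomes a single bond in diene 15, and the ketene acetal geometry of 14 and 15 (left undefined) is erased when ring A aromatizes. Intermediates 6, 11 and 16 are racemic and their stereocenters do not survive. TBS = tert-butyldimethylsilyl; geranyl = (2E)-3,7-dimethylocta-2,6-dien-1-yl.

**Step 1**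
Reactants: 1 4-(tert-butyldimethylsilyloxy)benzaldehyde; 2 diethyl [2-(methoxy(methyl)amino)-2-oxoethyl]phosphonate
Product: 4 (E)-3-[4-(tert-butyldimethylsilyloxy)phenyl]-N-methoxy-N-methylprop-2-enamide, via sodium phosphonate carbanion 3 (not isolated)
Conditions: 2 (1.1 equiv), NaH (1.05 equiv), THF, 0 °C; then 1, 0 °C → rt
Reagents that add atoms: none
Why: Horner–Wadsworth–Emmons olefination of an aromatic aldehyde with an amide-stabilized phosphonate anion is expected to be strongly E-selective, and the aryl silyl ether should tolerate the anhydrous medium because no excess hydride or alkoxide is present.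

**Step 2**
Reactants: 4 (E)-3-[4-(tert-butyldimethylsilyloxy)phenyl]-N-methoxy-N-methylprop-2-enamide; 5 ethynylmagnesium bromide
Product: 7 (E)-1-[4-(tert-butyldimethylsilyloxy)phenyl]pent-1-en-4-yn-3-one, via magnesium hemiaminal chelate 6 (not isolated)
Conditions: HC≡CMgBr (0.5 M in THF, 2.5 equiv), THF, 0 °C → rt; inverse quench into cold aq NaHSO4; product stored cold and used soon
Reagents that add atoms: none
Why: In this Weinreb ketone synthesis the five-membered magnesium chelate holds the tetrahedral adduct until the acidic inverse quench, so over-addition is excluded and the liberated N,O-dimethylhydroxylamine is protonated before it can add to the terminal ynone.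

**Step 3**
Reactants: 8 methyl acetoacetate; 9 geranyl bromide
Product: 11 methyl 2-geranylacetoacetate (racemic), via sodium enolate 10 (not isolated)
Conditions: 8 (1.5 equiv), NaH (1.2 equiv), THF, 0 °C; then 9 (1.0 equiv), 0 °C → rt
Reagents that add atoms: none
Why: Acetoacetic ester alkylation of the soft β-keto ester enolate with a primary allylic bromide should proceed by SN2 at carbon with the E-trisubstituted alkene retained, and the excess keto ester suppresses dialkylation.

**Step 4**
Reactants: 11 methyl 2-geranylacetoacetate
Product: 13 methyl (2E)-2-geranyl-3-methoxybut-2-enoate, via sodium enolate 12 (not isolated)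
Conditions: NaH (1.1 equiv), THF–N,N'-dimethylpropyleneurea (DMPU), 0 °C; Me2SO4 (1.2 equiv), 0 °C → rt; quench with aq NH3
Reagents that add atoms: dimethyl sulfate COS(=O)(=O)OC
Why: O-alkylation of a β-keto ester enolate is favoured here by the hard sulfate electrophile, the dissociating dipolar aprotic medium and the hindered, fully substituted α-carbon, and the basic conditions avoid any acid that could cyclize the geranyl chain.

**Step 5**
Reactants: 13 methyl (2E)-2-geranyl-3-methoxybut-2-enoate
Product: 15 2-geranyl-1,3-dimethoxy-1-(trimethylsilyloxy)buta-1,3-diene, via lithium dienolate 14 (not isolated)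
Conditions: LiN(i-Pr)2 (1.15 equiv), THF, −78 °C; Me3SiCl (1.3 equiv), −78 °C → rt; evaporate, take up in pentane, filter under argon, concentrate; use crude at once
Reagents that add atoms: chlorotrimethylsilane C[Si](C)(C)Cl
Why: γ-Deprotonation of the β-methoxy enoate gives the extended ester dienolate, which the hard silyl chloride traps on oxygen (the standard preparation of Brassard-type vinylketene silyl acetals), while the doubly allylic geranyl CH2 lacks carbonyl conjugation and should not compete.

**Step 6**
Reactants: 15 2-geranyl-1,3-dimethoxy-1-(trimethylsilyloxy)buta-1,3-diene (1.5 equiv); 7 (E)-1-[4-(tert-butyldimethylsilyloxy)phenyl]pent-1-en-4-yn-3-one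
Product: 18 xanthoangelol F 4-O-tert-butyldimethylsilyl ether, via cyclohexa-1,4-diene cycloadduct 16 (not isolated), via aryl trimethylsilyl ether 17 (not isolated)
Conditions: toluene, 0 °C → rt (50 °C if slow); then THF, 0.5 M aq HCl, 0 °C, short contact
Reagents that add atoms: none
Why: The electron-rich vinylketene acetal 15 and the electron-poor terminal alkyne of 7 should combine in a concerted but asynchronous normal-demand (4+2) cycloaddition in which the CH2 terminus of the diene (its most nucleophilic carbon) bonds to the unsubstituted alkyne carbon (C6') and the acetal carbon bonds to the acyl-bearing alkyne carbon (C1'), the closest known reaction type being the Diels–Alder benzannulation of Brassard-type 1-alkoxy-1-silyloxy-3-alkoxybutadienes with acetylenic ketones and esters. Ring A is closed in this single intermolecular cycloaddition as a six-membered carbocycle (bonds C1'–C2' and C5'–C6'), giving the cyclohexa-1,4-diene 16. Dilute acid then protonates the more basic methoxy oxygen of the mixed ketal at C2', methanol leaves, loss of a C5' proton gives arene 17, and the labile aryl O–SiMe3 bond is hydrolysed to the hydrogen-bonded C2' phenol. No stereocenter has to be controlled, because the only one formed (the ketal carbon of racemic 16) disappears on aromatization and the E alkenes of the geranyl chain and of the enone are not involved. Two selectivities are needed: orientation, which the matched polarization of the 1,1,3-trioxygenated diene and the ynone secures, and site selectivity within the cross-conjugated dienophile, which the unhindered, unsubstituted alkyne terminus should win over the β-aryl alkene that is deactivated by its donor aryl group. The geranyl group sits on C2 of the diene and is therefore delivered between the two oxygens at C3' without any regiochemical choice on an arene.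

**Step 7**
Reactants: 18 xanthoangelol F 4-O-tert-butyldimethylsilyl ether
Product: 19 xanthoangelol F
Conditions: Bu4NF (1.2 equiv), AcOH (1.5 equiv), THF, 0 °C
Reagents that add atoms: none
Why: Fluoride-mediated cleavage of the aryl silyl ether is driven by Si–F bond formation, and the acetic acid buffer keeps free phenoxide absent so that the 2'-hydroxychalcone should neither close to the flavanone nor isomerize.

**Compound list**

1 | 4-(tert-butyldimethylsilyloxy)benzaldehyde | CC(C)(C)[Si](C)(C)Oc1ccc(C=O)cc1 | starting material
2 | diethyl [2-(methoxy(methyl)amino)-2-oxoethyl]phosphonate | CCOP(=O)(CC(=O)N(C)OC)OCC | starting material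
3 | sodium salt of the α-carbanion of phosphonate 2 | CCOP(=O)([CH-]C(=O)N(C)OC)OCC.[Na+] | intermediate
4 | (E)-3-[4-(tert-butyldimethylsilyloxy)phenyl]-N-methoxy-N-methylprop-2-enamide | CON(C)C(=O)/C=C/c1ccc(O[Si](C)(C)C(C)(C)C)cc1 | intermediate
5 | ethynylmagnesium bromide | C#C[Mg]Br | starting material
6 | bromomagnesium alkoxide of the tetrahedral adduct of 4 and 5 (racemic; E alkene) | CON(C)C(O[Mg]Br)(C#C)/C=C/c1ccc(O[Si](C)(C)C(C)(C)C)cc1 | intermediate
7 | (E)-1-[4-(tert-butyldimethylsilyloxy)phenyl]pent-1-en-4-yn-3-one | C#CC(=O)/C=C/c1ccc(O[Si](C)(C)C(C)(C)C)cc1 | intermediate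
8 | methyl acetoacetate | COC(=O)CC(C)=O | starting material
9 | geranyl bromide, (2E)-1-bromo-3,7-dimethylocta-2,6-diene | CC(C)=CCC/C(C)=C/CBr | starting material
10 | sodium enolate of methyl acetoacetate | COC(=O)[CH-]C(C)=O.[Na+] | intermediate
11 | methyl 2-geranylacetoacetate, methyl (4E)-2-acetyl-5,9-dimethyldeca-4,8-dienoate (racemic) | COC(=O)C(C/C=C(\C)CCC=C(C)C)C(C)=O | intermediate
12 | sodium enolate of 11 | COC(=O)[C-](C/C=C(\C)CCC=C(C)C)C(C)=O.[Na+] | intermediate
13 | methyl (2E)-2-[(2E)-3,7-dimethylocta-2,6-dien-1-yl]-3-methoxybut-2-enoate | COC(=O)/C(C/C=C(\C)CCC=C(C)C)=C(\C)OC | intermediate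
14 | lithium dienolate of 13 (ketene acetal geometry undefined) | C=C(OC)C(C/C=C(\C)CCC=C(C)C)=C(OC)[O-].[Li+] | intermediate
15 | 2-[(2E)-3,7-dimethylocta-2,6-dien-1-yl]-1,3-dimethoxy-1-(trimethylsilyloxy)buta-1,3-diene (ketene acetal geometry undefined) | C=C(OC)C(C/C=C(\C)CCC=C(C)C)=C(OC)O[Si](C)(C)C | intermediate
16 | cyclohexa-1,4-diene cycloadduct: 1-cinnamoyl-type ring with C2' bearing OMe and OSiMe3, C3' geranyl, C4' OMe, C5' H2 (racemic at C2') | COC1=C(C/C=C(\C)CCC=C(C)C)C(OC)(O[Si](C)(C)C)C(C(=O)/C=C/c2ccc(O[Si](C)(C)C(C)(C)C)cc2)=CC1 | intermediate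
17 | (E)-3-[4-(tert-butyldimethylsilyloxy)phenyl]-1-[3-geranyl-4-methoxy-2-(trimethylsilyloxy)phenyl]prop-2-en-1-one | COc1ccc(C(=O)/C=C/c2ccc(O[Si](C)(C)C(C)(C)C)cc2)c(O[Si](C)(C)C)c1C/C=C(\C)CCC=C(C)C | intermediate
18 | xanthoangelol F 4-O-tert-butyldimethylsilyl ether, (E)-3-[4-(tert-butyldimethylsilyloxy)phenyl]-1-[3-geranyl-2-hydroxy-4-methoxyphenyl]prop-2-en-1-one | COc1ccc(C(=O)/C=C/c2ccc(O[Si](C)(C)C(C)(C)C)cc2)c(O)c1C/C=C(\C)CCC=C(C)C | intermediate
19 | xanthoangelol F, (E)-1-[3-geranyl-2-hydroxy-4-methoxyphenyl]-3-(4-hydroxyphenyl)prop-2-en-1-one | COc1ccc(C(=O)/C=C/c2ccc(O)cc2)c(O)c1C/C=C(\C)CCC=C(C)C | target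

**Step count**

Total: 7 steps. Longest linear sequence: 5 steps (steps 3, 4, 5, 6, 7, from methyl acetoacetate and geranyl bromide); the enynone branch (steps 1 and 2) joins at step 6.

**Steps most likely to fail**

1. Step 6. The nucleophilic diene may add in a stepwise vinylogous Michael sense and stop at an open-chain adduct. The cross-conjugated terminal ynone may oligomerize or be attacked at its styryl terminus. Aromatization may also expel trimethylsilanol in place of methanol, leaving C2' as a methyl ether. Fallback: the chalcone is built after ring A. Setting out from diene 15, cycloaddition with the simple dienophile but-3-yn-2-one (toluene, rt, then dilute aq HCl/THF), which has no competing alkene, should give 1-(3-geranyl-2-hydroxy-4-methoxyphenyl)ethanone F1. Claisen–Schmidt condensation of F1 with commercial 4-(tetrahydro-2H-pyran-2-yloxy)benzaldehyde (KOH, EtOH–H2O, rt) should give xanthoangelol F 4-O-tetrahydropyranyl ether F2. Mild acetal exchange (pyridinium p-toluenesulfonate, MeOH, rt) then returns to the route at target 19.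

2. Step 5. Enolization may be incomplete or misdirected (slow γ-deprotonation of a Z-configured enol ether, or deprotonation at the doubly allylic CH2), and the moisture-sensitive ketene acetal may hydrolyse during isolation.

3. Step 4. Methylation at the α-carbon may compete with O-methylation, giving the quaternary C-methyl keto ester. Fallback: the enol ether is made through a ketal instead of by enolate alkylation. Setting out from keto ester 11, ketalization (HC(OMe)3, MeOH, catalytic pyridinium p-toluenesulfonate, rt to 40 °C) should give methyl 2-geranyl-3,3-dimethoxybutanoate F3. Elimination of one methoxy group (Me3SiOTf, i-Pr2NEt, CH2Cl2, −20 °C → rt) returns to the route at enol ether 13. Any methyl 2-geranyl-3-methoxybut-3-enoate F4 formed alongside is taken on as well, since α-deprotonation in step 5 converts it into the same dienolate 14.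

**Further compounds**

F1 | step 6 | 1-(3-geranyl-2-hydroxy-4-methoxyphenyl)ethanone | COc1ccc(C(C)=O)c(O)c1C/C=C(\C)CCC=C(C)C
F2 | step 6 | xanthoangelol F 4-O-tetrahydropyranyl ether (racemic at the acetal carbon) | COc1ccc(C(=O)/C=C/c2ccc(OC3CCCCO3)cc2)c(O)c1C/C=C(\C)CCC=C(C)C
F3 | step 4 | methyl 2-geranyl-3,3-dimethoxybutanoate (racemic) | COC(=O)C(C/C=C(\C)CCC=C(C)C)C(C)(OC)OC
F4 | step 4 | methyl 2-geranyl-3-methoxybut-3-enoate (racemic) | COC(=O)C(C/C=C(\C)CCC=C(C)C)C(=C)OC
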